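Rate constants are what I would like for this flask, and the earlier runs yield one; the rest has to come from how those two runs differ.

in all of them: free catalyst 0.78 mM
- beta: substrate 0.10 M; reagent 0.50 M (fed, over 12 s); run made earlier
- eta: substrate 0.40 M; reagent 0.50 M (fed, over 12 s); run made earlier
- flask: substrate 0.20 M; reagent 0.500 M (fed, over 12 s); time 1.5 h

| run | time / min | substrate / % | target / % | uncatalysed product / % |
|---|---|---|---|---|
| beta | 8.00 | 0.6 | 94.2 | 3.3 |
| beta | 25.0 | 0 | 93.3 | 4.5 |
| beta | 40.0 | 0.5 | 94.1 | 4.7 |
| beta | 60.0 | 0 | 92.7 | 3.5 |
| beta | 90.0 | 0.2 | 94.4 | 3.5 |
| eta | 8.00 | 8.8 | 67.8 | 11.9 |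
| eta | 25.0 | 2.0 | 67.6 | 19.7 |
| eta | 40.0 | 0.1 | 68.7 | 20.5 |
| eta | 60.0 | 0.6 | 68.1 | 23.0 |
| eta | 90.0 | 0.2 | 67.9 | 22.0 |

(scatter of a reading: 0.5 percentage points)

- what was read earlier has a scatter of 0.5 percentage points, one standard deviation
- the reaction counts as stopped when no species that holds the substrate changes by six tenths of a point or more over the second half of the time

* at 1.5 h, what has stopped the reaction, if anything has (all of the substrate has reacted / it is still moving / forward and back rates have come level / the reagent has run out first)
* how much of the substrate has reacted by 1.5 h
* how much target there is at 1.5 h, in percent of the substrate charged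
* how much uncatalysed product there is at 1.5 h, in percent of the substrate charged

In the eta run substrate falls from 8.8% at 8.00 min to 2.0% at 25.0 min, which reads as a pseudo-first-order constant of 0.0872 min⁻¹, a half-life of 7.95 min. The flask has the same reagent charge against half of eta's [substrate], so I expect its drain to be no slower. Its 1.5 h then holds 11.3 such half-lives, which leaves hardly any substrate. Time is therefore not my question; the split is.

In eta, target reads 67.8% at the first reading and 67.9% at the last while substrate drains in between, so within the scatter of 0.5 percentage points eta's target has stopped rising by 8.00 min. I have no constant for that stopping, but I can compare the two runs. Target averages 93.7% in beta and 68.0% in eta, which lie 2.00 doublings of substrate apart. Each doubling thus costs 13 points. This toll, the points of target share lost per doubling of [substrate] with reagent and catalyst held, assumes a straight line in doublings, which two runs cannot test. Uncatalysed product likewise climbs from 3.90% to 21.8%, counting eta after its drain, or 9 points per doubling. The flask stands 1.00 doubling above beta, so I reckon target 80.9% and uncatalysed product 12.9%.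

The forecast says all of the substrate has reacted, with conversion 99.9%, target 89.5% and uncatalysed product 6.2%, on the ground that “the catalyst should carry nearly everything”. My target stands 8.6 points below it and my uncatalysed product 6.7 points above it.

The flask gives: all of the substrate has reacted, conversion >99.9%, target 83.2%, uncatalysed product 11.4%.

    substrate + free catalyst ⇌ free catalyst + open intermediate (K = 1.40, k = 478 L mol⁻¹ s⁻¹)
    free catalyst + open intermediate ⇌ catalyst intermediate (K = 129 L mol⁻¹, k = 1050 L mol⁻¹ s⁻¹)
    reagent + catalyst intermediate → free catalyst + target (k = 158 L mol⁻¹ s⁻¹)
    substrate + reagent → uncatalysed product (k = 0.00850 L mol⁻¹ s⁻¹)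
    free catalyst + target → spent catalyst (k = 1.17 L mol⁻¹ s⁻¹)

Counted from beta's average, the flask's doubling cost 10 points of target share, less than the toll of 13 points. The neighbouring flask has 0.12 M of substrate, with its other charges as in the flask, and stands 0.263 of a doubling above beta. The toll puts its target at 90.4% and its uncatalysed product at 6.26%; that neighbouring flask gives 91.4% and 5.78%.

All runs come from a simulation with constants of no real substance; noise was put on by code.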